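## Structural features

The target 7 is an achiral 2-(2-arylethyl)chromone. Ring A (the benzo ring C4a–C5–C6–C7–C8–C8a, methoxy groups on C6 and C7) is fused through C4a–C8a to ring C (the 4-pyranone O1–C2–C3–C4). C2 carries a CH2–CH2 tether to ring B, a 3-hydroxy-4-methoxyphenyl group. There is no stereocentre and no double-bond geometry to control. Ring A is 1,2,4-trioxygenated (O1 on C8a is para to the C6 methoxy group), and the C4 carbonyl sits on C4a, ortho to O1. The ring-B hydroxyl is the only free phenol among four aryl oxygens, so it must be carried through in differentiated form from an isovanillyl building block. Ring C is a vinylogous ester: alkoxide or hydroxide opens it at C2, the methylene on C2 is vinylogously acidic, and C2=C3 can be reduced under forcing hydrogenation. The real difficulty is therefore the convergent construction of ring C with its C2 alkyl chain, that is the C3–C4 and O1–C2 bonds. The key step exploits the ortho pair O1/C4: in a salicylaldehyde, O1 holds a metal next to the formyl C4–H, so C4 enters as an acyl-metal nucleophile, C3 as a carbene carbon, and O1 then closes onto C2.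

## Logic of the disconnections

7 back to 6. The bond cut is the O–CH2Ph bond on the ring-B oxygen. The cut is made because this oxygen must end as the only free phenol and must not act as an O–H donor toward a metal carbene. The gain is that the side-chain acid can be masked and activated in one operation. The demand on the forward step is cleavage of a benzyl aryl ether without reduction of C2=C3 and without loss of a methyl ether.

6 back to 3 and 4, through 5. The bonds cut are O1–C2 (dehydrative closure) and C3–C4. C4 leaves with ring A at the aldehyde oxidation level in 4, and C3 leaves with the side chain as the ylide carbon of 3. Both carbons react in reversed polarity: C4 as an acyl-metal donor instead of an acyl acceptor, C3 as an electrophilic carbene instead of an enolate. In one sentence, ring C is closed by rhodium-catalysed coupling of the formyl C4–H of 4 with the carbene carbon of 3. The gain is that ring C disappears and 6 falls into two fragments of similar size, one purchasable and one two steps from a purchasable acid. The demands are selectivity for the formyl C–H over aromatic C–H bonds, a single carbene insertion, and closure of O1 onto C2 of 5.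

3 back to 2. The bond cut is C2–C3 (chromone numbering), between the side-chain carbonyl and the ylide carbon. The cut is made because C3 can then be supplied as a one-carbon sulfur ylide reagent. The gain is that the side chain becomes a plain 3-arylpropanoate. The demand is acyl substitution at an enolisable ester by a weakly basic carbon nucleophile, with the product protected from further attack by its own ylide character.

2 back to 1. The bonds cut are the two O–benzyl bonds, ester and ether. Both are made in one alkylation, so protection costs no separate step. The gain is a purchasable acid that already holds the ring-B oxygen pattern. The demand is only exhaustive O-alkylation.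

## Other disconnections considered

Alternative 1: the first cut that comes to mind is C2–C3 together with O1–C2, with C3 left on ring A as an acetyl group. 1-(2-Hydroxy-4,5-dimethoxyphenyl)ethanone A1 would be O-acylated by 3-[3-(benzyloxy)-4-methoxyphenyl]propanoyl chloride A2 to aryl ester A3. The forward key step is the Baker–Venkataraman acyl migration of A3 under strong base to 5, followed by acid closure to 6.
- This spends four stoichiometric operations (activation, O-acylation, base-mediated migration, acid closure) on the two bonds that the chosen key step forms in one catalytic pot.
- The base that enolises the acetyl group of A3 can also cleave its aryl ester.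
- The direct Claisen variant (dianion of A1 with 2) is as short as the chosen route and is kept as the fallback. It is not chosen because it is the conventional cut and because proton transfer from the enolisable ester to the ketone dianion competes with C-acylation.

Alternative 2: cut the tether between its two carbons as an alkene. The forward key step is the vinylogous aldol condensation of 6,7-dimethoxy-2-methyl-4H-chromen-4-one A4 with 3-(benzyloxy)-4-methoxybenzaldehyde A5 under alkoxide to styrylchromone A6. Hydrogenation would then saturate the tether and remove the benzyl group to give 7.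
- A4 must first be made by building ring C classically from A1, so the key step simplifies only the tether and the route is longer.
- The alkoxide needed to deprotonate the C2 methyl group also adds at C2 and opens ring C.
- The final hydrogenation must distinguish the styryl double bond from C2=C3.

Alternative 3: cut C4–C4a, C3–C4 and O1–C2, with C4 supplied as carbon monoxide. The forward key step is a palladium-catalysed carbonylative Sonogashira coupling of 2-iodo-4,5-dimethoxyphenol A7 with 2-(benzyloxy)-4-(but-3-yn-1-yl)-1-methoxybenzene A8 under CO to ynone A9, closed by amine-mediated 6-endo addition of O1 to give 6.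
- Three bonds form in one step, but A8 needs a three- to four-step homologation to a terminal alkyne and A7 needs an iodination, so the route is about twice as long.
- A9 can also close 5-exo to an aurone.
- The secondary amine competes for the acyl-palladium intermediate, and pressurised CO is required.

Key step: step 3

Remark: 1 and 4 are taken as purchasable; 7 has no stereocentre, so no configurational descriptor is needed; chromone numbering (O1, C2, C3, C4, C4a, C5 to C8, C8a) is used throughout.

## Steps

Step 1
Reactants: 1 3-(3-hydroxy-4-methoxyphenyl)propanoic acid
Product: 2 benzyl 3-[3-(benzyloxy)-4-methoxyphenyl]propanoate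
Conditions: BnBr (2.5 equiv), K2CO3 (3 equiv), DMF, 60 °C
Reagents that add atoms: benzyl bromide, BrCc1ccccc1
Why: Double O-alkylation (Williamson ether synthesis and carboxylate alkylation): carbonate deprotonates both the acid and the phenol, and both oxyanions are benzylated by SN2; the benzyl ester is the acyl donor of step 2 and the benzyl ether masks the ring-B phenol.

Step 2
Reactants: 2 benzyl 3-[3-(benzyloxy)-4-methoxyphenyl]propanoate
Product: 3 4-[3-(benzyloxy)-4-methoxyphenyl]-1-[dimethyl(oxo)-λ6-sulfanylidene]butan-2-one
Conditions: Me3S(O)I (3.0 equiv), KOtBu (3.0 equiv), THF, reflux, 2 h; then 2, THF, reflux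
Reagents that add atoms: trimethylsulfoxonium iodide, C[S+](C)(C)=O.[I-]
Why: Acylation of dimethylsulfoxonium methylide (the Corey–Chaykovsky reagent) by an ester: addition–elimination expels benzyl oxide, and the β-keto sulfoxonium salt is deprotonated at once to the carbonyl-stabilised ylide 3, which shields the new ketone from a second attack; the ylide is too weak a base to enolise the ester.

Step 3
Reactants: 3 4-[3-(benzyloxy)-4-methoxyphenyl]-1-[dimethyl(oxo)-λ6-sulfanylidene]butan-2-one (1.0 equiv); 4 2-hydroxy-4,5-dimethoxybenzaldehyde (1.3 equiv)
Product: 6 2-{2-[3-(benzyloxy)-4-methoxyphenyl]ethyl}-6,7-dimethoxy-4H-chromen-4-one, via 1,3-diketone 5 (not isolated)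
Conditions: [(C5Me5)RhCl2]2 (2.5 mol %), AgSbF6 (10 mol %), NaOAc (30 mol %), AcOH (1.0 equiv), 1,2-dichloroethane, 90 °C, argon; then TsOH·H2O (20 mol %), 80 °C
Reagents that add atoms: none
Why: Acetate-assisted deprotonation of O1–H binds the cationic (C5Me5)Rh centre (trivalent rhodium) to ring A, and concerted metalation–deprotonation of the formyl C4–H gives a five-membered aroyl rhodacycle; C-coordination of 3 and loss of dimethyl sulfoxide give a rhodium α-oxo carbene, migratory insertion of the aroyl group forms C3–C4, and protonolysis by AcOH releases diketone 5 and the catalyst. The closest known reaction type is the (C5Me5)Rh-catalysed C–H acylmethylation and annulation with sulfoxonium ylides as carbene surrogates, including the formyl C–H of salicylaldehydes leading to chromones. Ring C then closes by 6-exo-trig attack of O1 on the C2 ketone to a hemiketal, followed by acid-catalysed loss of water; closure of O1 onto C4 would give a four-membered ring and is not available. No stereocentre is formed. The step needs formyl over aromatic C–H selectivity, which the O1 phenoxide chelate secures by placing only C4–H within reach of the metal. It also needs carbene transfer in preference to Corey–Chaykovsky epoxidation of the aldehyde, which the low nucleophilicity of the carbonyl-stabilised ylide secures. Single insertion is favoured by the slight excess of 4 and by the C6 methoxy group, which shields C5–H of the product from ketone-directed metalation. The benzyl ether keeps the ring-B oxygen from competing as an O–H donor for the carbene.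

Step 4
Reactants: 6 2-{2-[3-(benzyloxy)-4-methoxyphenyl]ethyl}-6,7-dimethoxy-4H-chromen-4-one
Product: 7 2-[2-(3-hydroxy-4-methoxyphenyl)ethyl]-6,7-dimethoxy-4H-chromen-4-one
Conditions: H2 (1 atm), Pd/C (10 wt % Pd), EtOAc/MeOH, rt, stopped at consumption of 6
Reagents that add atoms: none
Why: Hydrogenolysis of a benzyl aryl ether on palladium; at 1 atm this cleavage should be much faster than reduction of the vinylogous-ester C2=C3 of the chromone, and the methyl ethers are inert.

## Compound list

1 | 3-(3-hydroxy-4-methoxyphenyl)propanoic acid | COc1ccc(CCC(=O)O)cc1O | starting material
2 | benzyl 3-[3-(benzyloxy)-4-methoxyphenyl]propanoate | COc1ccc(CCC(=O)OCc2ccccc2)cc1OCc1ccccc1 | intermediate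
3 | 4-[3-(benzyloxy)-4-methoxyphenyl]-1-[dimethyl(oxo)-λ6-sulfanylidene]butan-2-one | COc1ccc(CCC(=O)C=S(C)(C)=O)cc1OCc1ccccc1 | intermediate
4 | 2-hydroxy-4,5-dimethoxybenzaldehyde | COc1cc(O)c(C=O)cc1OC | starting material
5 | 5-[3-(benzyloxy)-4-methoxyphenyl]-1-(2-hydroxy-4,5-dimethoxyphenyl)pentane-1,3-dione | COc1ccc(CCC(=O)CC(=O)c2cc(OC)c(OC)cc2O)cc1OCc1ccccc1 | intermediate
6 | 2-{2-[3-(benzyloxy)-4-methoxyphenyl]ethyl}-6,7-dimethoxy-4H-chromen-4-one | COc1ccc(CCc2cc(=O)c3cc(OC)c(OC)cc3o2)cc1OCc1ccccc1 | intermediate
7 | 2-[2-(3-hydroxy-4-methoxyphenyl)ethyl]-6,7-dimethoxy-4H-chromen-4-one | COc1ccc(CCc2cc(=O)c3cc(OC)c(OC)cc3o2)cc1O | target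

## Step count and least certain steps

Total step count: 4. Longest linear sequence: 4 steps (1 to 2 to 3 to 6 to 7); 4 enters at step 3.

Step 3 (key step). Three processes are most likely to go wrong.
- Catalyst turnover may stall on this electron-rich aldehyde, or the aroyl-rhodium intermediate may lose CO before the carbene is delivered.
- A second carbene insertion may occur at C5–H of the product, directed by the C4 carbonyl, if the ylide is in local excess.
- Cyclodehydration of 5 may be incomplete before the acid treatment.

Fallback: the classical C2–C3 construction. It sets out from 2 and uses purchasable 1-(2-hydroxy-4,5-dimethoxyphenyl)ethanone F1 (identical with A1). The dianion of F1 (LiN(SiMe3)2, 3.2 equiv, THF, −78 °C to rt) would be C-acylated by 2 in a Claisen condensation. This comes back to the route at 5, which the acid treatment of step 3 (TsOH·H2O, toluene, 80 °C) closes to 6.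

Step 2. The most likely failure is slow or incomplete acyl substitution, because an unactivated benzyl ester is a modest acceptor for the weakly nucleophilic methylide, and long heating erodes the ylide. Fallback: change of acyl donor. It sets out from 2, which is saponified (LiOH, THF/H2O) to 3-[3-(benzyloxy)-4-methoxyphenyl]propanoic acid F2. F2 is esterified with 4-nitrophenol (N,N'-dicyclohexylcarbodiimide, cat. DMAP, CH2Cl2) to 4-nitrophenyl 3-[3-(benzyloxy)-4-methoxyphenyl]propanoate F3. This activated ester should acylate the preformed methylide at 0 °C to rt and comes back to the route at 3.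

Step 4. Two processes are most likely to go wrong: over-reduction of C2=C3 of ring C after the benzyl group has gone, or stalled hydrogenolysis through poisoning of the palladium surface by sulfur or silver residues carried over from step 3. Fallback: non-reductive, Lewis-acid-mediated debenzylation. It sets out from 6 (BCl3, pentamethylbenzene as benzyl cation scavenger, CH2Cl2, −78 °C) and comes back at 7. At this temperature the methyl ethers, none of which is peri to the carbonyl, should remain intact; no new compound arises (entry F0).

## Further compounds

F1 | step 3 | 1-(2-hydroxy-4,5-dimethoxyphenyl)ethanone | CC(=O)c1cc(OC)c(OC)cc1O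
F2 | step 2 | 3-[3-(benzyloxy)-4-methoxyphenyl]propanoic acid | COc1ccc(CCC(=O)O)cc1OCc1ccccc1
F3 | step 2 | 4-nitrophenyl 3-[3-(benzyloxy)-4-methoxyphenyl]propanoate | COc1ccc(CCC(=O)Oc2ccc(cc2)[N+](=O)[O-])cc1OCc1ccccc1
F0 | step 4 | none | none
A1 | alternative 1 | 1-(2-hydroxy-4,5-dimethoxyphenyl)ethanone | CC(=O)c1cc(OC)c(OC)cc1O
A2 | alternative 1 | 3-[3-(benzyloxy)-4-methoxyphenyl]propanoyl chloride | COc1ccc(CCC(=O)Cl)cc1OCc1ccccc1
A3 | alternative 1 | 2-acetyl-4,5-dimethoxyphenyl 3-[3-(benzyloxy)-4-methoxyphenyl]propanoate | COc1ccc(CCC(=O)Oc2cc(OC)c(OC)cc2C(C)=O)cc1OCc1ccccc1
A4 | alternative 2 | 6,7-dimethoxy-2-methyl-4H-chromen-4-one | Cc1cc(=O)c2cc(OC)c(OC)cc2o1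
A5 | alternative 2 | 3-(benzyloxy)-4-methoxybenzaldehyde | COc1ccc(C=O)cc1OCc1ccccc1
A6 | alternative 2 | 2-{(E)-2-[3-(benzyloxy)-4-methoxyphenyl]ethenyl}-6,7-dimethoxy-4H-chromen-4-one | COc1ccc(/C=C/c2cc(=O)c3cc(OC)c(OC)cc3o2)cc1OCc1ccccc1
A7 | alternative 3 | 2-iodo-4,5-dimethoxyphenol | COc1cc(O)c(I)cc1OC
A8 | alternative 3 | 2-(benzyloxy)-4-(but-3-yn-1-yl)-1-methoxybenzene | C#CCCc1ccc(OC)c(OCc2ccccc2)c1
A9 | alternative 3 | 5-[3-(benzyloxy)-4-methoxyphenyl]-1-(2-hydroxy-4,5-dimethoxyphenyl)pent-2-yn-1-one | COc1ccc(CCC#CC(=O)c2cc(OC)c(OC)cc2O)cc1OCc1ccccc1
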